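## Retrosynthetic overview
1. The enol senecioate comes from a Cu-catalysed C–O coupling of an (E)-alkenyl-BF3K. That salt comes from the C6 aldehyde by Takai–Utimoto olefination, and the TBS group is removed last.
2. The cycloheptenone is the only ring of the target and is formed second. The C1–C2 bond is made by I/Li exchange of a (Z)-alkenyl iodide and attack on a γ-lactone carbonyl.
3. C2=C3, the CH2OTBS arm and the iodine handle are installed together by a new α-iodo-β-silyloxy ylide olefination of the C3 aldehyde (the proposed new step).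
4. C7 is set by trans-alkylation of the γ-lactone (a temporary ring, formed first) with 2-methoxyallyl bromide as masked acetonyl.
5. C5 (quaternary) and C6 are set by an enantioselective boron Ireland–Claisen rearrangement of neryl 3-cyanopropanoate.

**Assumption:** the (S,S)-controller in step 2 gives the enantiomer drawn; the sense is assigned by analogy, and the equally available (R,R)-controller is used if it turns out opposite.

**Atom labels:** C1–C7 follow cyclohept-2-en-1-one numbering of the target (C1 = C=O, C2 = C–CH2OH). The target is (5S,6S,7R) with 5-CH3, the 6-alkenyl group and the 7-acetonyl group all cis.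

## Route

Step 1
Reactants: 1 nerol; 2 3-cyanopropanoic acid
Product: 3 neryl 3-cyanopropanoate
Conditions: DCC, DMAP (cat.), CH2Cl2, 0 °C → rt
Reagents that add atoms: none
Why: Steglich esterification joins the two commercial pieces under neutral conditions that leave the (Z)-alkene and the nitrile untouched, and no stereocentre is formed.

Step 2
Reactants: 3 neryl 3-cyanopropanoate
Product: 6 (2S,3S)-2-(cyanomethyl)-3-ethenyl-3,7-dimethyloct-6-enoic acid, via boron ketene acetal 4 (not isolated), via acyloxyborane 5 (not isolated)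
Conditions: (S,S)-[3,5-(CF3)2C6H3SO2NHCH(Ph)]2, BBr3, CH2Cl2 (forms the bromoborane); then 3, i-Pr2NEt, CH2Cl2, −78 → −20 °C; aq. work-up
Reagents that add atoms: none
Why: In this enantioselective boron-mediated Ireland–Claisen rearrangement, soft enolisation gives the Z(O)-ketene acetal at the ester only (the nitrile is the weaker Lewis base), the chair transition state of the (Z)-alkene puts CH3 and the CH2CN arm equatorial and so fixes quaternary C5 relative to C6, and the C2-symmetric diazaborolidine selects one enantiomeric chair.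

Step 3
Reactants: 6 (2S,3S)-2-(cyanomethyl)-3-ethenyl-3,7-dimethyloct-6-enoic acid
Product: 8 (3S,4S)-4-ethenyl-3-(hydroxymethyl)-4,8-dimethylnon-7-enenitrile, via acylimidazole 7 (not isolated)
Conditions: CDI, THF, rt; then NaBH4, H2O, 0 °C
Reagents that add atoms: none
Why: Acylimidazole activation followed by borohydride reduction reduces the hindered carboxyl group without regiochemical ambiguity, spares the nitrile and the alkenes, and touches no stereocentre.

Step 4
Reactants: 8 (3S,4S)-4-ethenyl-3-(hydroxymethyl)-4,8-dimethylnon-7-enenitrile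
Product: 10 (4S)-4-[(3S)-3,7-dimethylocta-1,6-dien-3-yl]oxolan-2-one, via potassium hydroxy carboxylate 9 (not isolated)
Conditions: KOH, EtOH–H2O, 80 °C; then 1 M HCl to pH 3, rt
Reagents that add atoms: potassium hydroxide, [K+].[OH-]; water, O
Why: Alkaline nitrile hydrolysis is assisted by the neighbouring alkoxide, γ-lactonisation is spontaneous on acidification, and C6 lies β to the carbonyl so it cannot epimerise.

Step 5
Reactants: 10 (4S)-4-[(3S)-3,7-dimethylocta-1,6-dien-3-yl]oxolan-2-one
Product: 12 (4S)-4-[(3S)-1-hydroxy-3,7-dimethyloct-6-en-3-yl]oxolan-2-one, via alkylborane 11 (not isolated)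
Conditions: 9-BBN, THF, rt; then NaBO3·4H2O, H2O, rt
Reagents that add atoms: sodium perborate, [Na+].[Na+].O[B-]1(O)OO[B-](O)(O)OO1
Why: In this hydroboration–oxidation, 9-BBN picks the monosubstituted vinyl group over the trisubstituted alkene, ignores the lactone and adds anti-Markovnikov to give C4H2–C3H2OH, and perborate is mild enough for the lactone.

Step 6
Reactants: 12 (4S)-4-[(3S)-1-hydroxy-3,7-dimethyloct-6-en-3-yl]oxolan-2-one
Product: 13 (3S)-3,7-dimethyl-3-[(3S)-5-oxooxolan-3-yl]oct-6-enal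
Conditions: DMP, CH2Cl2, rt
Reagents that add atoms: none
Why: Dess–Martin oxidation stops at the aldehyde and leaves the alkene, the lactone and both stereocentres alone.

Step 7
Reactants: 14 (2-bromoethoxy)(tert-butyl)dimethylsilane; 15 triphenylphosphine
Product: 16 [2-(tert-butyldimethylsilyloxy)ethyl]triphenylphosphonium bromide
Conditions: MeCN, reflux
Reagents that add atoms: none
Why: SN2 quaternisation of PPh3 by an unhindered primary bromide gives the crystalline salt.

Step 8
Reactants: 13 (3S)-3,7-dimethyl-3-[(3S)-5-oxooxolan-3-yl]oct-6-enal; 16 [2-(tert-butyldimethylsilyloxy)ethyl]triphenylphosphonium bromide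
Product: 20 (4S)-4-[(2Z,5S)-1-(tert-butyldimethylsilyloxy)-2-iodo-5,9-dimethyldeca-2,8-dien-5-yl]oxolan-2-one, via ylide 17 (not isolated), via iodophosphonium iodide 18 (not isolated), via iodo ylide 19 (not isolated)
Conditions: 16, n-BuLi, THF, −78 → 0 °C; I2, −78 °C; NaHMDS, −20 °C; then 13, −78 °C
Reagents that add atoms: iodine, II
Why: Proposed new method: a non-stabilised α-iodo ylide that also carries a β-silyloxy arm (19, made by iodination and re-deprotonation of ylide 17) acts as a linchpin that delivers C2, its CH2OTBS group and the iodine handle in one olefination that forms the future ring bond C2=C3; addition to the unhindered aldehyde should pass through an early, irreversible, puckered [2+2] transition state in which the bulkier CH2OTBS points away from the aldehyde chain so that iodine ends up cis to C4 (Z, the geometry ring closure needs), while the poor silanolate leaving group, the lower basicity of the iodo ylide and the −78 °C regime hold back β-elimination to a vinylphosphonium salt; the closest known reaction type is the Stork–Zhao type Wittig olefination with α-halo ylides, which gives (Z)-α-haloalkenes but has only been run with H or a plain alkyl group on the ylide carbon.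

Step 9
Reactants: 21 1-bromo-2,2-dimethoxypropane
Product: 22 2-methoxyallyl bromide (3-bromo-2-methoxyprop-1-ene)
Conditions: i-Pr2NEt·TsOH (cat.), neat, 150–190 °C, distil
Reagents that add atoms: none
Why: Acid-catalysed thermal loss of methanol from the ketal (ketal-to-enol-ether elimination) gives the reactive acetonyl equivalent.

Step 10
Reactants: 20 (4S)-4-[(2Z,5S)-1-(tert-butyldimethylsilyloxy)-2-iodo-5,9-dimethyldeca-2,8-dien-5-yl]oxolan-2-one; 22 2-methoxyallyl bromide
Product: 24 (3R,4S)-4-[(2Z,5S)-1-(tert-butyldimethylsilyloxy)-2-iodo-5,9-dimethyldeca-2,8-dien-5-yl]-3-(2-methoxyprop-2-en-1-yl)oxolan-2-one, via lithium enolate 23 (not isolated)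
Conditions: LiHMDS, THF, −78 °C; 22, DMPU, −78 → −40 °C
Reagents that add atoms: none
Why: In this kinetic lactone enolate alkylation the allylic bromide approaches anti to the very large tert-alkyl group on C6, giving the trans-3,4-disubstituted lactone, which sets C7 (R) and corresponds to the cis relation of acetonyl and C6 side chain in the seven-membered ring.

Step 11
Reactants: 24 (3R,4S)-4-[(2Z,5S)-1-(tert-butyldimethylsilyloxy)-2-iodo-5,9-dimethyldeca-2,8-dien-5-yl]-3-(2-methoxyprop-2-en-1-yl)oxolan-2-one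
Product: 27 (5S,6S,7R)-2-[(tert-butyldimethylsilyloxy)methyl]-6-(hydroxymethyl)-5-methyl-5-(4-methylpent-3-en-1-yl)-7-(2-oxopropyl)cyclohept-2-en-1-one, via alkenyllithium 25 (not isolated), via enol ether 26 (not isolated)
Conditions: t-BuLi (2.1 equiv), Et2O–THF, −100 → −78 °C; AcOH, −78 °C; then aq. oxalic acid (cat.), THF, 0 °C
Reagents that add atoms: water, O
Why: In this Parham-type cyclisation, iodine–lithium exchange outruns attack on the lactone and keeps the alkene geometry, the (Z)-alkenyllithium adds to the lactone carbonyl from the face that carries the C5 arm to give a bridged hemiketal alkoxide that cannot over-add, and the cold AcOH quench plus brief enol-ether hydrolysis release the enone, the C6-CH2OH group and the acetonyl ketone without touching C5, C6 or C7.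

Step 12
Reactants: 27 (5S,6S,7R)-2-[(tert-butyldimethylsilyloxy)methyl]-6-(hydroxymethyl)-5-methyl-5-(4-methylpent-3-en-1-yl)-7-(2-oxopropyl)cyclohept-2-en-1-one
Product: 28 (1S,2S,7R)-5-[(tert-butyldimethylsilyloxy)methyl]-2-methyl-2-(4-methylpent-3-en-1-yl)-6-oxo-7-(2-oxopropyl)cyclohept-4-ene-1-carbaldehyde
Conditions: DMP, CH2Cl2, 0 °C → rt
Reagents that add atoms: none
Why: Dess–Martin oxidation of the only free alcohol proceeds under near-neutral conditions, so the α-centres C6 and C7 keep their configuration.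

Step 13
Reactants: 28 (1S,2S,7R)-5-[(tert-butyldimethylsilyloxy)methyl]-2-methyl-2-(4-methylpent-3-en-1-yl)-6-oxo-7-(2-oxopropyl)cyclohept-4-ene-1-carbaldehyde
Product: 29 (5S,6S,7R)-6-[(E)-2-(pinacolboryl)ethenyl] analogue of 27
Conditions: Cl2CHBpin, CrCl2, LiI, THF, rt
Reagents that add atoms: 2-(dichloromethyl)-4,4,5,5-tetramethyl-1,3,2-dioxaborolane, CC1(C)OB(C(Cl)Cl)OC1(C)C
Why: In this Takai–Utimoto olefination the gem-dichromium boryl reagent is non-basic, attacks the aldehyde in preference to both ketones and gives the (E)-alkenylboronate.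

Step 14
Reactants: 29 (5S,6S,7R)-6-[(E)-2-(pinacolboryl)ethenyl] analogue of 27
Product: 30 potassium (E)-alkenyltrifluoroborate of 29
Conditions: KHF2, MeOH–H2O, rt, 1 h
Reagents that add atoms: potassium hydrogen difluoride, F.[F-].[K+]
Why: Pinacol boronate to trifluoroborate exchange keeps the alkene geometry, and an alkyl TBS ether survives KHF2 at room temperature for this time.

Step 15
Reactants: 30 potassium (E)-alkenyltrifluoroborate of 29; 31 3-methylbut-2-enoic acid (senecioic acid)
Product: 32 O-TBS ether of the target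
Conditions: CuBr (cat.), DMAP (cat.), 4 Å MS, O2 (1 atm), MeCN, 40 °C
Reagents that add atoms: none
Why: In this Chan–Lam type aerobic copper coupling of an alkenyltrifluoroborate and a carboxylic acid, transmetalation and C–O reductive elimination proceed with retention and give only the (E)-enol ester, and the excess acid buffers DMAP so that C7 is not epimerised.

Step 16
Reactants: 32 O-TBS ether of the target
Product: 33 target CNP0247522.1
Conditions: HF·pyridine, pyridine–THF, 0 °C → rt
Reagents that add atoms: none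
Why: Buffered fluoride desilylation frees the allylic alcohol without cleaving the enol ester, cyclising the 1,4-diketone or epimerising C7.

## Compound list

1 | nerol, (2Z)-3,7-dimethylocta-2,6-dien-1-ol | CC(C)=CCC/C(C)=C\CO | starting material
2 | 3-cyanopropanoic acid | N#CCCC(=O)O | starting material
3 | neryl 3-cyanopropanoate | CC(C)=CCC/C(C)=C\COC(=O)CCC#N | intermediate
4 | Z(O)-boron ketene acetal of 3 (CH2CN cis to O–B, boron in the (S,S)-diazaborolidine) | N#CC/C=C(/OC/C=C(/C)CCC=C(C)C)OB1N(S(=O)(=O)c2cc(cc(c2)C(F)(F)F)C(F)(F)F)[C@@H](c2ccccc2)[C@H](c2ccccc2)N1S(=O)(=O)c1cc(cc(c1)C(F)(F)F)C(F)(F)F | intermediate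
5 | acyloxyborane of acid 6 | N#CC[C@H](C(=O)OB1N(S(=O)(=O)c2cc(cc(c2)C(F)(F)F)C(F)(F)F)[C@@H](c2ccccc2)[C@H](c2ccccc2)N1S(=O)(=O)c1cc(cc(c1)C(F)(F)F)C(F)(F)F)[C@@](C)(CCC=C(C)C)C=C | intermediate
6 | (2S,3S)-2-(cyanomethyl)-3-ethenyl-3,7-dimethyloct-6-enoic acid | N#CC[C@H](C(=O)O)[C@@](C)(CCC=C(C)C)C=C | intermediate
7 | N-acylimidazole of 6 | N#CC[C@H](C(=O)n1ccnc1)[C@@](C)(CCC=C(C)C)C=C | intermediate
8 | (3S,4S)-4-ethenyl-3-(hydroxymethyl)-4,8-dimethylnon-7-enenitrile | N#CC[C@H](CO)[C@@](C)(CCC=C(C)C)C=C | intermediate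
9 | potassium (3S,4S)-4-ethenyl-3-(hydroxymethyl)-4,8-dimethylnon-7-enoate | [K+].[O-]C(=O)C[C@H](CO)[C@@](C)(CCC=C(C)C)C=C | intermediate
10 | (4S)-4-[(3S)-3,7-dimethylocta-1,6-dien-3-yl]oxolan-2-one | O=C1C[C@H](CO1)[C@@](C)(CCC=C(C)C)C=C | intermediate
11 | B-alkyl-9-BBN adduct of 10 (boron on the former vinyl terminus) | O=C1C[C@H](CO1)[C@@](C)(CCC=C(C)C)CCB1C2CCCC1CCC2 | intermediate
12 | (4S)-4-[(3S)-1-hydroxy-3,7-dimethyloct-6-en-3-yl]oxolan-2-one | O=C1C[C@H](CO1)[C@@](C)(CCC=C(C)C)CCO | intermediate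
13 | (3S)-3,7-dimethyl-3-[(3S)-5-oxooxolan-3-yl]oct-6-enal | O=C1C[C@H](CO1)[C@@](C)(CCC=C(C)C)CC=O | intermediate
14 | (2-bromoethoxy)(tert-butyl)dimethylsilane | BrCCO[Si](C)(C)C(C)(C)C | starting material
15 | triphenylphosphine | c1ccc(cc1)P(c1ccccc1)c1ccccc1 | starting material
16 | [2-(tert-butyldimethylsilyloxy)ethyl]triphenylphosphonium bromide | [Br-].CC(C)(C)[Si](C)(C)OCC[P+](c1ccccc1)(c1ccccc1)c1ccccc1 | intermediate
17 | [2-(tert-butyldimethylsilyloxy)ethylidene]triphenylphosphorane | CC(C)(C)[Si](C)(C)OCC=P(c1ccccc1)(c1ccccc1)c1ccccc1 | intermediate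
18 | [2-(tert-butyldimethylsilyloxy)-1-iodoethyl]triphenylphosphonium iodide | [I-].CC(C)(C)[Si](C)(C)OCC(I)[P+](c1ccccc1)(c1ccccc1)c1ccccc1 | intermediate
19 | [2-(tert-butyldimethylsilyloxy)-1-iodoethylidene]triphenylphosphorane | CC(C)(C)[Si](C)(C)OCC(I)=P(c1ccccc1)(c1ccccc1)c1ccccc1 | intermediate
20 | (4S)-4-[(2Z,5S)-1-(tert-butyldimethylsilyloxy)-2-iodo-5,9-dimethyldeca-2,8-dien-5-yl]oxolan-2-one (iodine cis to C4) | O=C1C[C@H](CO1)[C@@](C)(CCC=C(C)C)C/C=C(\I)CO[Si](C)(C)C(C)(C)C | intermediate
21 | 1-bromo-2,2-dimethoxypropane | COC(C)(CBr)OC | starting material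
22 | 2-methoxyallyl bromide | COC(=C)CBr | intermediate
23 | lithium enolate of 20 | [Li+].[O-]C1=C[C@H](CO1)[C@@](C)(CCC=C(C)C)C/C=C(\I)CO[Si](C)(C)C(C)(C)C | intermediate
24 | (3R,4S)-trans-lactone: 20 carrying a 2-methoxyprop-2-en-1-yl group at C3 of the lactone (= C7) | O=C1[C@H](CC(=C)OC)[C@H](CO1)[C@@](C)(CCC=C(C)C)C/C=C(\I)CO[Si](C)(C)C(C)(C)C | intermediate
25 | (Z)-alkenyllithium from 24 (Li in place of I) | O=C1[C@H](CC(=C)OC)[C@H](CO1)[C@@](C)(CCC=C(C)C)C/C=C(\[Li])CO[Si](C)(C)C(C)(C)C | intermediate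
26 | (5S,6S,7R)-2-[(tert-butyldimethylsilyloxy)methyl]-6-(hydroxymethyl)-7-(2-methoxyprop-2-en-1-yl)-5-methyl-5-(4-methylpent-3-en-1-yl)cyclohept-2-en-1-one | COC(=C)C[C@H]1C(=O)C(CO[Si](C)(C)C(C)(C)C)=CC[C@](C)(CCC=C(C)C)[C@H]1CO | intermediate
27 | (5S,6S,7R)-2-[(tert-butyldimethylsilyloxy)methyl]-6-(hydroxymethyl)-5-methyl-5-(4-methylpent-3-en-1-yl)-7-(2-oxopropyl)cyclohept-2-en-1-one | CC(=O)C[C@H]1C(=O)C(CO[Si](C)(C)C(C)(C)C)=CC[C@](C)(CCC=C(C)C)[C@H]1CO | intermediate
28 | 6-formyl analogue of 27 (CHO in place of CH2OH, same configuration) | CC(=O)C[C@H]1C(=O)C(CO[Si](C)(C)C(C)(C)C)=CC[C@](C)(CCC=C(C)C)[C@H]1C=O | intermediate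
29 | 6-[(E)-2-(4,4,5,5-tetramethyl-1,3,2-dioxaborolan-2-yl)ethenyl] analogue of 27 | CC(=O)C[C@H]1C(=O)C(CO[Si](C)(C)C(C)(C)C)=CC[C@](C)(CCC=C(C)C)[C@H]1/C=C/B2OC(C)(C)C(C)(C)O2 | intermediate
30 | potassium (E)-alkenyltrifluoroborate of 29 | CC(=O)C[C@H]1C(=O)C(CO[Si](C)(C)C(C)(C)C)=CC[C@](C)(CCC=C(C)C)[C@H]1/C=C/[B-](F)(F)F.[K+] | intermediate
31 | 3-methylbut-2-enoic acid | CC(C)=CC(=O)O | starting material
32 | O-TBS ether of the target | CC(=O)C[C@H]1C(=O)C(CO[Si](C)(C)C(C)(C)C)=CC[C@](C)(CCC=C(C)C)[C@H]1/C=C/OC(=O)C=C(C)C | intermediate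
33 | CNP0247522.1, (5S,6S,7R)-2-(hydroxymethyl)-5-methyl-5-(4-methylpent-3-en-1-yl)-6-[(E)-2-(3-methylbut-2-enoyloxy)ethenyl]-7-(2-oxopropyl)cyclohept-2-en-1-one | CC(=O)C[C@H]1C(=O)C(CO)=CC[C@](C)(CCC=C(C)C)[C@H]1/C=C/OC(=O)C=C(C)C | target

## Step count and risks

Total step count: 16.
Longest linear sequence: 14 steps, from 1 to 33 (steps 1–6, 8, 10–16).

**Step 8 (the proposed new olefination).**
- Risks: β-elimination of silanolate from 18 or 19, loss of iodine, or a modest Z:E ratio.
- Fallback (known chemistry only): it sets out from 13 and comes back at 20. A Wittig reaction of 13 with commercial (triphenylphosphoranylidene)acetaldehyde in warm toluene gives the (E)-enal F1. Nucleophile-catalysed α-iodination (I2, DMAP, K2CO3, THF–H2O) leaves the isolated alkene alone and gives the (Z)-2-iodoenal F2. Luche reduction (NaBH4, CeCl3, MeOH, −40 °C) spares the lactone and gives the (Z)-2-iodoallylic alcohol F3. TBSCl and imidazole then convert it into 20.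

**Step 11 (ring closure).**
- Risks: attack of t-BuLi on the lactone, proton transfer from C7–H, or a slow seven-membered closure.
- Fallback: it sets out from 24 and comes back at 28. DIBAL-H (1.05 equiv, CH2Cl2, −78 °C) gives the lactol F4. Its open hydroxy-aldehyde form closes the ring in an intramolecular Nozaki–Hiyama–Kishi reaction (CrCl2, NiCl2 cat., DMSO, high dilution) to the enol-ether diol F5. An oxalic acid work-up turns this into the keto diol F6. Excess DMP oxidises both carbinols at once to 28.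

**Step 15 (C–O coupling).**
- Risks: protodeboronation, a slow reaction at the hindered alkenyl group, or epimerisation at C7.
- Fallback: it sets out from 29 and comes back at 32. NaBO3 in THF–H2O oxidises the alkenylboronate to the homologous aldehyde F7. O-Acylation of the aldehyde enol with 3-methylbut-2-enoic anhydride (DMAP, Et3N, CH2Cl2) gives E/Z enol esters. The (E)-isomer 32 is separated from them by chromatography.

## Further compounds

F1 | step 8 | (2E,5S)-5,9-dimethyl-5-[(3S)-5-oxooxolan-3-yl]deca-2,8-dienal | O=C1C[C@H](CO1)[C@@](C)(CCC=C(C)C)C/C=C/C=O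
F2 | step 8 | (2Z,5S)-2-iodo-5,9-dimethyl-5-[(3S)-5-oxooxolan-3-yl]deca-2,8-dienal | O=C1C[C@H](CO1)[C@@](C)(CCC=C(C)C)C/C=C(\I)C=O
F3 | step 8 | (4S)-4-[(2Z,5S)-1-hydroxy-2-iodo-5,9-dimethyldeca-2,8-dien-5-yl]oxolan-2-one | O=C1C[C@H](CO1)[C@@](C)(CCC=C(C)C)C/C=C(\I)CO
F4 | step 11 | lactol of 24 (anomer mixture) | OC1[C@H](CC(=C)OC)[C@H](CO1)[C@@](C)(CCC=C(C)C)C/C=C(\I)CO[Si](C)(C)C(C)(C)C
F5 | step 11 | C1 carbinol of 26 (epimer mixture at C1) | COC(=C)C[C@H]1C(O)C(CO[Si](C)(C)C(C)(C)C)=CC[C@](C)(CCC=C(C)C)[C@H]1CO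
F6 | step 11 | C1 carbinol of 27 (epimer mixture at C1) | CC(=O)C[C@H]1C(O)C(CO[Si](C)(C)C(C)(C)C)=CC[C@](C)(CCC=C(C)C)[C@H]1CO
F7 | step 15 | 6-(2-oxoethyl) analogue of 27 | CC(=O)C[C@H]1C(=O)C(CO[Si](C)(C)C(C)(C)C)=CC[C@](C)(CCC=C(C)C)[C@H]1CC=O
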